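**Plan**
1. The target is a linear chain of seven oxygenated benzene rings, lettered A (2,4,6-trihydroxyphenyl end) to G (3,4,5-trihydroxyphenyl end), joined by six diaryl ether oxygens.
2. Retrosynthesis first removes all O-alkyl groups (15 Me, 1 Et), then cuts ring E itself at E C2–C3 and E C1–C6.
3. The enabling feature is ring E: a benzene with O on C1, C3, C4 and C5 and H on C2 and C6. E C1–C2 map onto an aryl ethynyl ether already bonded through O to ring D C2. E C3–C6 map onto a 3-ethoxy-4-aryloxycyclobutenone already bonded through O to ring F C1.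
4. Forward, rings A→B→C→D are joined by three rounds of Cu-catalysed O-arylation of a 2,6-dimethoxyphenol with a bromobenzaldehyde, each followed by Baeyer–Villiger unmasking of the next phenol; the ring D C2–OH then becomes O–C≡CH.
5. Rings F and G are joined by a Chan–Lam coupling; Br→OH, O-carboxymethylation and a ketene/ethoxyacetylene [2+2] give the cyclobutenone. The benzannulation closes ring E last and BBr3 frees the 17 hydroxyls.
6. Stereochemistry: the target has none; the racemic sp3 carbon of the cyclobutenone becomes aromatic in the key step.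

Key step: step 15

Remark: the target is achiral (no stereocentre, no configurationally stable axis), so "single enantiomer" reduces to the constitution. Ring E is numbered C1 (O to ring D), C3 (OH), C4 (O to ring F), C5 (OH). Compounds 1, 2, 9, 14, 19, 20, 25 and 28 are taken as purchasable.

**Step 1**
Reactants: 1 2,4,6-trimethoxyphenol; 2 4-bromo-2,6-dimethoxybenzaldehyde
Product: 3 AB aldehyde 2,6-dimethoxy-4-(2,4,6-trimethoxyphenoxy)benzaldehyde
Conditions: CuI (10 mol%), picolinic acid (20 mol%), K3PO4, DMSO, 90 °C, Ar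
Reagents that add atoms: none
Why: Ullmann-type Cu-catalysed O-arylation; the bromide of 2 is unhindered and activated by the para-formyl group, and the picolinic acid system accepts di-ortho-substituted phenoxides.

**Step 2**
Reactants: 3 AB aldehyde
Product: 5 AB phenol 2,6-dimethoxy-4-(2,4,6-trimethoxyphenoxy)phenol, via AB aryl formate 4 (not isolated)
Conditions: mCPBA, NaHCO3, CH2Cl2, 0 °C → rt; aq. Na2S2O3 wash; K2CO3, MeOH, rt, Ar
Reagents that add atoms: mCPBA OOC(=O)c1cccc(Cl)c1
Why: Baeyer–Villiger (Dakin-type) oxidation in which the electron-rich 2,4,6-trioxygenated aryl group migrates in preference to H, followed by methanolysis of the formate.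

**Step 3**
Reactants: 5 AB phenol; 2 4-bromo-2,6-dimethoxybenzaldehyde
Product: 6 ABC aldehyde 4-[2,6-dimethoxy-4-(2,4,6-trimethoxyphenoxy)phenoxy]-2,6-dimethoxybenzaldehyde
Conditions: CuI (10 mol%), picolinic acid (20 mol%), K3PO4, DMSO, 90 °C, Ar
Reagents that add atoms: none
Why: The same Ullmann-type O-arylation as step 1, with the same phenol class (2,6-dimethoxyphenol) and the same activated bromide.

**Step 4**
Reactants: 6 ABC aldehyde
Product: 8 ABC phenol 4-[2,6-dimethoxy-4-(2,4,6-trimethoxyphenoxy)phenoxy]-2,6-dimethoxyphenol, via ABC aryl formate 7 (not isolated)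
Conditions: mCPBA, NaHCO3, CH2Cl2, 0 °C → rt; aq. Na2S2O3 wash; K2CO3, MeOH, rt, Ar
Reagents that add atoms: mCPBA OOC(=O)c1cccc(Cl)c1
Why: Baeyer–Villiger oxidation of a 2,6-dimethoxy-4-aryloxybenzaldehyde with aryl migration, as in step 2, then formate methanolysis.

**Step 5**
Reactants: 9 5-bromo-1,2,3-trimethoxybenzene
Product: 10 6-bromo-2,3,4-trimethoxybenzaldehyde
Conditions: Cl2CHOMe, TiCl4, CH2Cl2, −10 → 0 °C; ice-water
Reagents that add atoms: dichloromethyl methyl ether COC(Cl)Cl; water O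
Why: Rieche formylation; the two open positions of 9 are equivalent and each is ortho and para to a methoxy group, so a single aldehyde with CHO between C–Br and C–OMe should form.

**Step 6**
Reactants: 8 ABC phenol; 10 6-bromo-2,3,4-trimethoxybenzaldehyde
Product: 11 ABCD aldehyde 6-{4-[2,6-dimethoxy-4-(2,4,6-trimethoxyphenoxy)phenoxy]-2,6-dimethoxyphenoxy}-2,3,4-trimethoxybenzaldehyde
Conditions: CuI (20 mol%), picolinic acid (40 mol%), K3PO4, DMSO, 90–100 °C, Ar
Reagents that add atoms: none
Why: Ullmann-type O-arylation in which the ortho-formyl group activates the C–Br bond and assists copper insertion, while the other ortho position of the bromide is unsubstituted.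

**Step 7**
Reactants: 11 ABCD aldehyde
Product: 13 ABCD phenol 6-{4-[2,6-dimethoxy-4-(2,4,6-trimethoxyphenoxy)phenoxy]-2,6-dimethoxyphenoxy}-2,3,4-trimethoxyphenol, via ABCD aryl formate 12 (not isolated)
Conditions: mCPBA, NaHCO3, CH2Cl2, 0 °C → rt; aq. Na2S2O3 wash; K2CO3, MeOH, rt, Ar
Reagents that add atoms: mCPBA OOC(=O)c1cccc(Cl)c1
Why: Baeyer–Villiger oxidation of an aldehyde flanked by OAr and OMe and para to OMe, so aryl migration is strongly favoured and the ring D C2–OH is unmasked after formate cleavage.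

**Step 8**
Reactants: 13 ABCD phenol; 14 trichloroethylene
Product: 15 ABCD (E)-1,2-dichlorovinyl ether (ArO–CCl=CHCl on ring D C2)
Conditions: K2CO3, DMF, 70 °C
Reagents that add atoms: none
Why: Base converts trichloroethylene into dichloroacetylene and the phenoxide adds anti across this small linear electrophile (standard dichlorovinyl ether route to ynol ethers), which the two ortho substituents should not hinder.

**Step 9**
Reactants: 15 ABCD (E)-1,2-dichlorovinyl ether
Product: 18 ABCD ethynyl ether (ArO–C≡CH on ring D C2), via chloroethynyl ether 16 (not isolated), via lithium aryloxyacetylide 17 (not isolated)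
Conditions: n-BuLi (2.3 equiv), THF, −78 → −40 °C; MeOH, −78 °C; filtration through Et3N-deactivated silica, used at once
Reagents that add atoms: none
Why: β-Elimination of HCl followed by Cl/Li exchange gives the lithium ynolate ether, which is protonated to the terminal ynol ether; at −78 °C both events should be much faster than ortho-lithiation of the methoxyarenes.

**Step 10**
Reactants: 19 4-bromo-2,6-dimethoxyphenol; 20 3,4,5-trimethoxyphenylboronic acid
Product: 21 FG bromide 5-bromo-1,3-dimethoxy-2-(3,4,5-trimethoxyphenoxy)benzene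
Conditions: Cu(OAc)2, pyridine, 4 Å MS, CH2Cl2, air, rt
Reagents that add atoms: none
Why: Chan–Lam–Evans O-arylation, which proceeds at room temperature, leaves the aryl bromide untouched and is known to accept 2,6-disubstituted phenols.

**Step 11**
Reactants: 21 FG bromide
Product: 24 FG phenol 3,5-dimethoxy-4-(3,4,5-trimethoxyphenoxy)phenol, via FG aryllithium 22 (not isolated), via FG dimethyl boronate 23 (not isolated)
Conditions: n-BuLi, THF, −78 °C; B(OMe)3, −78 °C → rt; 30% H2O2, aq. NaOH, 0 °C → rt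
Reagents that add atoms: hydrogen peroxide OO
Why: Br/Li exchange at an unhindered position, borylation and oxidative 1,2-aryl shift from boron to oxygen (ipso-hydroxylation of an arylboronate).

**Step 12**
Reactants: 24 FG phenol; 25 bromoacetic acid
Product: 26 FG aryloxyacetic acid 2-[3,5-dimethoxy-4-(3,4,5-trimethoxyphenoxy)phenoxy]acetic acid
Conditions: NaH (2.5 equiv), THF, 0 → 65 °C; aq. HCl
Reagents that add atoms: none
Why: Williamson etherification of an unhindered sodium phenoxide with sodium bromoacetate formed in the flask.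

**Step 13**
Reactants: 26 FG aryloxyacetic acid
Product: 27 FG aryloxyacetyl chloride
Conditions: (COCl)2, cat. DMF, CH2Cl2, 0 °C → rt; evaporate, use crude
Reagents that add atoms: oxalyl chloride ClC(=O)C(=O)Cl
Why: Acid chloride formation through the catalytic Vilsmeier-type chloroiminium species, carried out without Lewis acid so that the electron-rich rings are not acylated.

**Step 14**
Reactants: 27 FG aryloxyacetyl chloride; 28 ethoxyacetylene
Product: 30 (±)-3-ethoxy-4-[3,5-dimethoxy-4-(3,4,5-trimethoxyphenoxy)phenoxy]cyclobut-2-en-1-one, via FG aryloxyketene 29 (not isolated)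
Conditions: ethoxyacetylene (3 equiv, hexane solution), Et3N (slow addition), CH2Cl2, 0 °C → rt
Reagents that add atoms: none
Why: Dehydrochlorination gives the aryloxyketene, which undergoes ketene–ynol ether [2+2] cycloaddition with the nucleophilic CH terminus of ethoxyacetylene bonding to the ketene carbonyl carbon, so OEt ends at C3 and OAr at C4; the C4 stereocentre forms racemic and needs no control because step 15 removes it.

**Step 15**
Reactants: 18 ABCD ethynyl ether; 30 (±)-3-ethoxy-4-(FG-aryloxy)cyclobutenone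
Product: 35 heptamer phenol (ring E = 1,4-bis(aryloxy)-3-hydroxy-5-ethoxybenzene; all other hydroxyls as OMe), via vinylketene 31 (not isolated), via vinylcyclobutenone 32 (not isolated), via dienylketene 33 (not isolated), via cyclohexadienone 34 (not isolated)
Conditions: 30 (1.5 equiv), PhMe, 80 → 110 °C, Ar, sealed tube; then K2CO3, MeOH, rt
Reagents that add atoms: none
Why: Heating opens cyclobutenone 30 by 4π-electrocyclic cleavage of its C1–C4 bond (aryloxy group rotating outward) to vinylketene 31, whose carbonyl carbon is attacked by the terminal CH of ynol ether 18 in a regioselective [2+2] cycloaddition that gives 4-vinylcyclobutenone 32 and forms the ring E C2–C3 and C1–C6 bonds. A second 4π opening gives dienylketene 33, and ring E is closed by 6π-electrocyclisation between the ketene carbon and the aryloxy-bearing vinyl terminus (re-forming E C3–C4) to cyclohexadienone 34, which tautomerises to phenol 35. The closest known reaction is the Danheiser benzannulation of cyclobutenones with ynol ethers, which delivers resorcinol monoethers of this substitution type. No stereocentre remains, since the racemic sp3 carbons of 30, 32 and 34 all become aromatic. The only selectivity needed is the orientation of the [2+2] step, secured by the matched polarisation of the ketene (electrophilic at C=O) and the ynol ether (nucleophilic at the carbon β to oxygen); this places the ring D oxygen meta to the new OH, the FG-aryloxy group ortho to it and the ethoxy group on the other side of that aryloxy group. The two ortho substituents on ring D twist the aryl ring out of conjugation with the ether oxygen, so the alkyne keeps ynol-ether nucleophilicity, and any product O-acylated by excess vinylketene is returned to 35 by the methanolysis work-up.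

**Step 16**
Reactants: 35 heptamer phenol
Product: 36 target CNP0304148.0 (heptadecahydroxy heptamer)
Conditions: BBr3 (ca. 3 equiv per ether), CH2Cl2, −78 °C → rt; MeOH then H2O, 0 °C, Ar; Sephadex LH-20
Reagents that add atoms: none
Why: Lewis acid-mediated ether cleavage in which bromide attacks the methyl and ethyl carbons of the boron–ether adducts, while the diaryl ether C–O bonds have no sp3 carbon to attack and should survive.

**Compound list**
1 | 2,4,6-trimethoxyphenol | COc1cc(OC)c(O)c(OC)c1 | starting material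
2 | 4-bromo-2,6-dimethoxybenzaldehyde | COc1cc(Br)cc(OC)c1C=O | starting material
3 | AB aldehyde, 2,6-dimethoxy-4-(2,4,6-trimethoxyphenoxy)benzaldehyde | COc1cc(OC)c(Oc2cc(OC)c(C=O)c(OC)c2)c(OC)c1 | intermediate
4 | AB aryl formate, 2,6-dimethoxy-4-(2,4,6-trimethoxyphenoxy)phenyl formate | COc1cc(OC)c(Oc2cc(OC)c(OC=O)c(OC)c2)c(OC)c1 | intermediate
5 | AB phenol, 2,6-dimethoxy-4-(2,4,6-trimethoxyphenoxy)phenol | COc1cc(OC)c(Oc2cc(OC)c(O)c(OC)c2)c(OC)c1 | intermediate
6 | ABC aldehyde, 4-[2,6-dimethoxy-4-(2,4,6-trimethoxyphenoxy)phenoxy]-2,6-dimethoxybenzaldehyde | COc1cc(OC)c(Oc2cc(OC)c(Oc3cc(OC)c(C=O)c(OC)c3)c(OC)c2)c(OC)c1 | intermediate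
7 | ABC aryl formate | COc1cc(OC)c(Oc2cc(OC)c(Oc3cc(OC)c(OC=O)c(OC)c3)c(OC)c2)c(OC)c1 | intermediate
8 | ABC phenol, 4-[2,6-dimethoxy-4-(2,4,6-trimethoxyphenoxy)phenoxy]-2,6-dimethoxyphenol | COc1cc(OC)c(Oc2cc(OC)c(Oc3cc(OC)c(O)c(OC)c3)c(OC)c2)c(OC)c1 | intermediate
9 | 5-bromo-1,2,3-trimethoxybenzene | COc1cc(Br)cc(OC)c1OC | starting material
10 | 6-bromo-2,3,4-trimethoxybenzaldehyde | COc1cc(Br)c(C=O)c(OC)c1OC | intermediate
11 | ABCD aldehyde, 6-{4-[2,6-dimethoxy-4-(2,4,6-trimethoxyphenoxy)phenoxy]-2,6-dimethoxyphenoxy}-2,3,4-trimethoxybenzaldehyde | COc1cc(OC)c(Oc2cc(OC)c(Oc3cc(OC)c(Oc4cc(OC)c(OC)c(OC)c4C=O)c(OC)c3)c(OC)c2)c(OC)c1 | intermediate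
12 | ABCD aryl formate | COc1cc(OC)c(Oc2cc(OC)c(Oc3cc(OC)c(Oc4cc(OC)c(OC)c(OC)c4OC=O)c(OC)c3)c(OC)c2)c(OC)c1 | intermediate
13 | ABCD phenol, 6-{4-[2,6-dimethoxy-4-(2,4,6-trimethoxyphenoxy)phenoxy]-2,6-dimethoxyphenoxy}-2,3,4-trimethoxyphenol | COc1cc(OC)c(Oc2cc(OC)c(Oc3cc(OC)c(Oc4cc(OC)c(OC)c(OC)c4O)c(OC)c3)c(OC)c2)c(OC)c1 | intermediate
14 | trichloroethylene | ClC=C(Cl)Cl | starting material
15 | ABCD (E)-1,2-dichlorovinyl ether | COc1cc(OC)c(Oc2cc(OC)c(Oc3cc(OC)c(Oc4cc(OC)c(OC)c(OC)c4O/C(Cl)=C\Cl)c(OC)c3)c(OC)c2)c(OC)c1 | intermediate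
16 | ABCD chloroethynyl ether | COc1cc(OC)c(Oc2cc(OC)c(Oc3cc(OC)c(Oc4cc(OC)c(OC)c(OC)c4OC#CCl)c(OC)c3)c(OC)c2)c(OC)c1 | intermediate
17 | ABCD lithium aryloxyacetylide | COc1cc(OC)c(Oc2cc(OC)c(Oc3cc(OC)c(Oc4cc(OC)c(OC)c(OC)c4OC#C[Li])c(OC)c3)c(OC)c2)c(OC)c1 | intermediate
18 | ABCD ethynyl ether (O–C≡CH on ring D C2) | COc1cc(OC)c(Oc2cc(OC)c(Oc3cc(OC)c(Oc4cc(OC)c(OC)c(OC)c4OC#C)c(OC)c3)c(OC)c2)c(OC)c1 | intermediate
19 | 4-bromo-2,6-dimethoxyphenol | COc1cc(Br)cc(OC)c1O | starting material
20 | 3,4,5-trimethoxyphenylboronic acid | COc1cc(B(O)O)cc(OC)c1OC | starting material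
21 | FG bromide, 5-bromo-1,3-dimethoxy-2-(3,4,5-trimethoxyphenoxy)benzene | Brc1cc(OC)c(Oc2cc(OC)c(OC)c(OC)c2)c(OC)c1 | intermediate
22 | FG aryllithium | [Li]c1cc(OC)c(Oc2cc(OC)c(OC)c(OC)c2)c(OC)c1 | intermediate
23 | FG dimethyl boronate | COB(OC)c1cc(OC)c(Oc2cc(OC)c(OC)c(OC)c2)c(OC)c1 | intermediate
24 | FG phenol, 3,5-dimethoxy-4-(3,4,5-trimethoxyphenoxy)phenol | Oc1cc(OC)c(Oc2cc(OC)c(OC)c(OC)c2)c(OC)c1 | intermediate
25 | bromoacetic acid | OC(=O)CBr | starting material
26 | FG aryloxyacetic acid, 2-[3,5-dimethoxy-4-(3,4,5-trimethoxyphenoxy)phenoxy]acetic acid | OC(=O)COc1cc(OC)c(Oc2cc(OC)c(OC)c(OC)c2)c(OC)c1 | intermediate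
27 | FG aryloxyacetyl chloride | ClC(=O)COc1cc(OC)c(Oc2cc(OC)c(OC)c(OC)c2)c(OC)c1 | intermediate
28 | ethoxyacetylene | CCOC#C | starting material
29 | FG aryloxyketene | O=C=COc1cc(OC)c(Oc2cc(OC)c(OC)c(OC)c2)c(OC)c1 | intermediate
30 | (±)-3-ethoxy-4-[3,5-dimethoxy-4-(3,4,5-trimethoxyphenoxy)phenoxy]cyclobut-2-en-1-one (racemic) | CCOC1=CC(=O)C1Oc1cc(OC)c(Oc2cc(OC)c(OC)c(OC)c2)c(OC)c1 | intermediate
31 | vinylketene, 3-ethoxy-4-(FG-aryloxy)buta-1,3-dien-1-one (geometry as expected from outward rotation of OAr) | O=C=C/C(OCC)=C/Oc1cc(OC)c(Oc2cc(OC)c(OC)c(OC)c2)c(OC)c1 | intermediate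
32 | vinylcyclobutenone, 3-(ABCD-aryloxy)-4-[1-ethoxy-2-(FG-aryloxy)vinyl]cyclobut-2-en-1-one (racemic) | COc1cc(OC)c(Oc2cc(OC)c(Oc3cc(OC)c(Oc4cc(OC)c(OC)c(OC)c4OC5=CC(=O)C5/C(OCC)=C/Oc6cc(OC)c(Oc7cc(OC)c(OC)c(OC)c7)c(OC)c6)c(OC)c3)c(OC)c2)c(OC)c1 | intermediate
33 | dienylketene, 3-(ABCD-aryloxy)-5-ethoxy-6-(FG-aryloxy)hexa-1,3,5-trien-1-one (central C=C with the chain carbons cis) | COc1cc(OC)c(Oc2cc(OC)c(Oc3cc(OC)c(Oc4cc(OC)c(OC)c(OC)c4O/C(=C/C(OCC)=C/Oc5cc(OC)c(Oc6cc(OC)c(OC)c(OC)c6)c(OC)c5)C=C=O)c(OC)c3)c(OC)c2)c(OC)c1 | intermediate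
34 | cyclohexadienone, 3-(ABCD-aryloxy)-5-ethoxy-6-(FG-aryloxy)cyclohexa-2,4-dien-1-one (racemic) | COc1cc(OC)c(Oc2cc(OC)c(Oc3cc(OC)c(Oc4cc(OC)c(OC)c(OC)c4OC5=CC(=O)C(Oc6cc(OC)c(Oc7cc(OC)c(OC)c(OC)c7)c(OC)c6)C(OCC)=C5)c(OC)c3)c(OC)c2)c(OC)c1 | intermediate
35 | heptamer phenol: ring E 3-hydroxy-5-ethoxy, rings A–D, F and G fully O-methylated | COc1cc(OC)c(Oc2cc(OC)c(Oc3cc(OC)c(Oc4cc(OC)c(OC)c(OC)c4Oc4cc(O)c(Oc5cc(OC)c(Oc6cc(OC)c(OC)c(OC)c6)c(OC)c5)c(OCC)c4)c(OC)c3)c(OC)c2)c(OC)c1 | intermediate
36 | CNP0304148.0, heptadecahydroxy heptamer | Oc1cc(O)c(Oc2cc(O)c(Oc3cc(O)c(Oc4cc(O)c(O)c(O)c4Oc4cc(O)c(Oc5cc(O)c(Oc6cc(O)c(O)c(O)c6)c(O)c5)c(O)c4)c(O)c3)c(O)c2)c(O)c1 | target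

**Totals**
Total step count: 16.
Longest linear sequence: 10 steps (1, 2, 3, 4, 6, 7, 8, 9, 15, 16).

**Steps most likely to fail**

Step 15. The vinylketene may dimerise, or be consumed by acylation, faster than it adds to the bulky aryl ynol ether, and the ynol ether may oligomerise at the temperature the vinylogous-ester cyclobutenone needs for ring opening. The fallback sets out from 21 and abandons the ring construction in favour of bringing ring E in preformed as 19. Br/Li exchange on 21, borylation with B(OMe)3 and acidic hydrolysis would give [3,5-dimethoxy-4-(3,4,5-trimethoxyphenoxy)phenyl]boronic acid F1. Chan–Lam coupling of F1 with 19 (Cu(OAc)2, pyridine, air) would give the EFG bromide 5-bromo-2-[3,5-dimethoxy-4-(3,4,5-trimethoxyphenoxy)phenoxy]-1,3-dimethoxybenzene F2. Ullmann coupling of F2 with the ABCD phenol 13 (CuI, picolinic acid, K3PO4, DMSO) would give the heptadecamethyl ether of the heptamer F3. BBr3 cleavage under the conditions of step 16 would bring the route back at 36.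

Step 14. The aryloxyketene may oligomerise or follow amine-initiated pathways before ethoxyacetylene intercepts it, and the enol ether of the product may hydrolyse during isolation. The fallback sets out from 27 and replaces the alkyne by the more nucleophilic ketene diethyl acetal. Et3N with 1,1-diethoxyethene would give (±)-2-[3,5-dimethoxy-4-(3,4,5-trimethoxyphenoxy)phenoxy]-3,3-diethoxycyclobutan-1-one F4 by ketene–ketene acetal [2+2] cycloaddition. Elimination of ethanol on basic alumina, through enolisation toward the unsubstituted CH2, would return the route at 30.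

Step 16. Ether cleavage at sixteen sites may stop short and leave partly alkylated congeners, and the free polyphenol may autoxidise during chromatographic isolation. The fallback sets out from 35 and changes the isolation to derivatise, purify and release. The crude BBr3 product would be peracetylated (Ac2O, pyridine) to the heptadecaacetate F5, which is stable on silica and allows incompletely dealkylated material to be separated. Acid-catalysed methanolysis (AcCl in degassed MeOH) would then release 36.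

**Further compounds**
F1 | step 15 | [3,5-dimethoxy-4-(3,4,5-trimethoxyphenoxy)phenyl]boronic acid | OB(O)c1cc(OC)c(Oc2cc(OC)c(OC)c(OC)c2)c(OC)c1
F2 | step 15 | 5-bromo-2-[3,5-dimethoxy-4-(3,4,5-trimethoxyphenoxy)phenoxy]-1,3-dimethoxybenzene | Brc1cc(OC)c(Oc2cc(OC)c(Oc3cc(OC)c(OC)c(OC)c3)c(OC)c2)c(OC)c1
F3 | step 15 | heptadecamethyl ether of the heptamer | COc1cc(OC)c(Oc2cc(OC)c(Oc3cc(OC)c(Oc4cc(OC)c(OC)c(OC)c4Oc4cc(OC)c(Oc5cc(OC)c(Oc6cc(OC)c(OC)c(OC)c6)c(OC)c5)c(OC)c4)c(OC)c3)c(OC)c2)c(OC)c1
F4 | step 14 | (±)-2-[3,5-dimethoxy-4-(3,4,5-trimethoxyphenoxy)phenoxy]-3,3-diethoxycyclobutan-1-one | CCOC1(OCC)CC(=O)C1Oc1cc(OC)c(Oc2cc(OC)c(OC)c(OC)c2)c(OC)c1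
F5 | step 16 | heptadecaacetate of the target | CC(=O)Oc1cc(OC(C)=O)c(Oc2cc(OC(C)=O)c(Oc3cc(OC(C)=O)c(Oc4cc(OC(C)=O)c(OC(C)=O)c(OC(C)=O)c4Oc4cc(OC(C)=O)c(Oc5cc(OC(C)=O)c(Oc6cc(OC(C)=O)c(OC(C)=O)c(OC(C)=O)c6)c(OC(C)=O)c5)c(OC(C)=O)c4)c(OC(C)=O)c3)c(OC(C)=O)c2)c(OC(C)=O)c1
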